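The ratio [starting material]/[reagent] in Tuesday's flask opened at 3.20, so reagent was the limiting reagent, and target had a ceiling of 31.2% of the starting material charged.

| setting | Monday's | Thursday's | Tuesday's |
|---|---|---|---|
| starting material | 0.0800 M | 0.0800 M | 0.0800 M |
| reagent | 0.0880 M | 0.0440 M | 0.0250 M |
| time |  |  | 34 h |

- Monday's run (time / h: [target] / M): 6.8: 0.01335; 14: 0.02298; 20: 0.02908; 27: 0.03425; 34: 0.03799
- Thursday's run (time / h: [target] / M): 6.8: 0.00682; 14: 0.01249; 20: 0.01630; 27: 0.01967; 34: 0.02274

(each reading ± 2 × 10⁻⁴ M)

1. the exponent of [reagent] in the starting rate at the charge of the Monday's run (at the point where two percent of the starting material have become target)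
2. target in the Tuesday's run at 34 h, as a share of the starting material charged

- Overall: starting material + reagent -> target.
- Constant volume, constant temperature.
- The analysis sees a species whether free or bound.
- "The second partner" is reagent.
- An order is taken over about fifteen percent of the charge, up and down.

I went to logarithms first. The mean rates up to the first readings of Monday's and Thursday's runs stood at 1.96 to one, for reagent charges of 2.00 to one, and that put the exponent of [reagent] at 0.969. I took it as one, and assumed one for starting material, which neither run varied.

For a rate k[starting material][reagent], ln([starting material]/[reagent]) moves in a straight line with time, with a slope of k times the difference of the charges. So I carried the clock constant k, the mean rate up to Thursday's first reading over the product of the two concentrations at the halfway point of that conversion, which I read as 0.323 M⁻¹ h⁻¹.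

In my reckoning with this k, holding [starting material] at its charge made Tuesday's reagent decay pseudo-first-order and gave a bound from above of 18.3%. Holding it at the 0.0550 M that Tuesday's charge leaves once its reagent has reacted one to one gave a bound from below of 14.2%. The clock itself tightened this: for Tuesday's flask it put the climb of the logarithm over 34 h at 0.603, which took the reckoned ratio to 5.85, and that meant 17.1% of the starting material charged.

The forecast said an exponent of 0.98 (from 0.85 to 1.1) and, for Tuesday's target, 17% (from 15.5% to 18.2%), a share inside my bracket, and of Monday's late readings it said “That shouldn't matter at Tuesday's low product”.

Tuesday's flask gave 17.0%, and the exponent at Monday's charge came out at 1.0.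

    starting material ⇌ intermediate, settled at all times (0.4820)
    intermediate + reagent → target (1.663 M⁻¹ h⁻¹)
    2 starting material ⇌ idle substrate dimer, settled at all times (14.90 M⁻¹)
    target + reagent → side product (0.08676 M⁻¹ h⁻¹)

Loss of target with reagent to side product moves the readings by 10 in units of the scatter (root mean square), yet it made little difference to Tuesday's target. On Monday's run, the same k put target at half of the starting material charged at 33.7 h, and the flask reached that point at 38.1 h.

All runs come from a simulation for substances that don't exist.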